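## Retrosynthetic overview

- The target is reached from its 7‑O‑acetate by lipase‑catalysed deacetylation under neutral conditions, so the flavanone ring is never exposed to base and C2 cannot racemise through the ring‑opened chalcone.
- The 7‑O‑acetyl flavanone is disconnected at the C2–aryl bond: Rh/chiral‑diene asymmetric 1,4‑addition of a chromenylboronic acid to 7‑acetoxychromone sets the only stereocentre (2R).
- The boronic acid comes from 6‑bromo‑2,2‑dimethyl‑8‑prenyl‑2H‑chromene, made by propargyl‑ether Claisen/oxa‑6π cyclisation of 4‑bromo‑2‑prenylphenol, itself from 4‑bromophenol by allyl Claisen rearrangement and cross‑metathesis.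
- Ring order: the benzopyranone ring is bought intact as 7‑hydroxychromone. The only ring constructed is the 2,2‑dimethylpyran of the chromene, before fragment union. No ring is formed after the stereocentre is set.

Assumption 1: the SMILES encodes the (2R)‑flavanone (the natural product is 2S), and the route is designed for 2R.
Assumption 2: 7‑hydroxy‑4H‑chromen‑4‑one is treated as a catalogue compound; if not, it is made from 2,4‑dihydroxyacetophenone via the DMF‑DMA enaminone and acid cyclisation.

## Route

**Step 1**
Reactants: 1 (4‑bromophenol), 2 (allyl bromide)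
Product: 3, 1‑(allyloxy)‑4‑bromobenzene
Conditions: K2CO3, acetone, reflux
Reagents that add atoms: allyl bromide, C=CCBr
Why: Williamson O‑allylation of a phenoxide with a reactive primary allylic halide is essentially quantitative.

**Step 2**
Reactants: 3 (1‑(allyloxy)‑4‑bromobenzene)
Product: 4, 2‑allyl‑4‑bromophenol
Conditions: N,N‑diethylaniline, 200 °C
Reagents that add atoms: none
Why: Aromatic Claisen rearrangement; the para position is blocked by Br and both ortho positions are equivalent, so a single ortho‑allyl phenol forms.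

**Step 3**
Reactants: 4 (2‑allyl‑4‑bromophenol), 5 (2‑methyl‑2‑butene)
Product: 6, 4‑bromo‑2‑(3‑methylbut‑2‑en‑1‑yl)phenol
Conditions: Grubbs II (3 mol %), 2‑methyl‑2‑butene (large excess)/CH2Cl2, 35–40 °C, sealed
Reagents that add atoms: 2‑methyl‑2‑butene, CC=C(C)C
Why: Olefin cross‑metathesis of a terminal allyl arene with excess 2‑methyl‑2‑butene gives the prenyl group with loss of propene; the free phenol and aryl bromide are tolerated.

**Step 4**
Reactants: 6 (4‑bromo‑2‑prenylphenol), 7 (3‑chloro‑3‑methylbut‑1‑yne)
Product: 8, 4‑bromo‑1‑[(2‑methylbut‑3‑yn‑2‑yl)oxy]‑2‑(3‑methylbut‑2‑en‑1‑yl)benzene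
Conditions: DBU, CuCl2·2H2O (cat.), MeCN, 0 °C → rt
Reagents that add atoms: 3‑chloro‑3‑methylbut‑1‑yne, CC(C)(Cl)C#C
Why: Cu‑catalysed propargylic etherification (via a copper acetylide/allenylidene‑type electrophile) O‑alkylates even ortho‑substituted phenols with the tertiary propargylic chloride.

**Step 5**
Reactants: 8 (aryl 1,1‑dimethylpropargyl ether)
Product: 9, 6‑bromo‑2,2‑dimethyl‑8‑(3‑methylbut‑2‑en‑1‑yl)‑2H‑chromene
Conditions: N,N‑diethylaniline, 185 °C
Reagents that add atoms: none
Why: Propargyl Claisen rearrangement to the only free ortho carbon, then enolisation, 1,5‑H shift and oxa‑6π electrocyclisation give the 2,2‑dimethylchromene; the basic medium keeps the prenyl group intact.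

**Step 6**
Reactants: 9 (bromochromene), 10 (triisopropyl borate)
Product: 11, [2,2‑dimethyl‑8‑(3‑methylbut‑2‑en‑1‑yl)‑2H‑chromen‑6‑yl]boronic acid
Conditions: n‑BuLi, THF, −78 °C; B(OiPr)3, −78 °C → rt; sat. aq NH4Cl
Reagents that add atoms: triisopropyl borate, CC(C)OB(OC(C)C)OC(C)C (boron); water, O (boronic acid oxygens on hydrolysis)
Why: Br–Li exchange is fast at −78 °C and the aryllithium is trapped by the borate; the mildly acidic work‑up hydrolyses the boronate without touching the acid‑sensitive prenyl and chromene alkenes.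

**Step 7**
Reactants: 12 (7‑hydroxy‑4H‑chromen‑4‑one), 13 (acetic anhydride)
Product: 14, 4‑oxo‑4H‑chromen‑7‑yl acetate
Conditions: Ac2O, pyridine, DMAP (cat.), CH2Cl2, 0 °C → rt
Reagents that add atoms: acetic anhydride, CC(=O)OC(C)=O
Why: Phenol acylation; the acetate removes the donor effect of the free 7‑OH so the chromone stays electrophilic in step 8, and it is a group a lipase can later remove.

**Step 8**
Reactants: 14 (7‑acetoxychromone), 11 (chromenylboronic acid, 1.5 equiv)
Product: 15, (2R)‑2‑[2,2‑dimethyl‑8‑(3‑methylbut‑2‑en‑1‑yl)‑2H‑chromen‑6‑yl]‑4‑oxo‑3,4‑dihydro‑2H‑chromen‑7‑yl acetate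
Conditions: [RhCl(C2H4)2]2 (1.5 mol %), (R,R)‑Ph‑bod* [(1R,4R)‑2,5‑diphenylbicyclo[2.2.2]octa‑2,5‑diene] (3.3 mol %), aq KOH (3 mol %, only to form Rh–OH), 1,4‑dioxane/H2O 10:1, 30 °C, degassed
Reagents that add atoms: none beyond the two reactants (water supplies only H)
Why: Hayashi–Miyaura Rh(I)-catalysed asymmetric 1,4‑addition: the aryl–Rh(diene*) species adds across the chromone C2=C3 on one enantioface to create C2 as (R), while the isolated alkenes and the aryl acetate are inert at 30 °C under near‑neutral conditions. The (R) sense is predicted by analogy with (R,R)‑diene → (R)‑3‑arylcyclohexanone (recalled from memory, not verified) and must be confirmed by chiral HPLC/CD, switching to the (S,S)‑ligand if reversed.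

**Step 9**
Reactants: 15 (7‑O‑acetyl flavanone)
Product: 16, ent‑abyssinone III, (2R)‑7‑hydroxy‑2‑[2,2‑dimethyl‑8‑(3‑methylbut‑2‑en‑1‑yl)‑2H‑chromen‑6‑yl]‑2,3‑dihydro‑4H‑chromen‑4‑one
Conditions: immobilised lipase (Burkholderia cepacia lipase, Amano PS‑IM; CAL‑B as alternative), n‑BuOH (5–10 equiv), THF, 40–45 °C; filter, chromatograph without base
Reagents that add atoms: none
Why: Lipase (serine hydrolase) alcoholysis transfers the aryl acetate to n‑butanol at neutral pH, avoiding the base‑induced E1cB ring opening to the 2'‑hydroxychalcone that would racemise C2; the 7‑O‑acyl group of flavanones is a good lipase substrate and sits remote from the bulky B‑ring.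

## Compound list

1 | 4‑bromophenol | Oc1ccc(Br)cc1 | starting material
2 | allyl bromide | C=CCBr | starting material
3 | 1‑(allyloxy)‑4‑bromobenzene | C=CCOc1ccc(Br)cc1 | intermediate
4 | 2‑allyl‑4‑bromophenol | C=CCc1cc(Br)ccc1O | intermediate
5 | 2‑methyl‑2‑butene | CC=C(C)C | starting material
6 | 4‑bromo‑2‑(3‑methylbut‑2‑en‑1‑yl)phenol | CC(C)=CCc1cc(Br)ccc1O | intermediate
7 | 3‑chloro‑3‑methylbut‑1‑yne | CC(C)(Cl)C#C | starting material
8 | 4‑bromo‑1‑[(2‑methylbut‑3‑yn‑2‑yl)oxy]‑2‑(3‑methylbut‑2‑en‑1‑yl)benzene | CC(C)=CCc1cc(Br)ccc1OC(C)(C)C#C | intermediate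
9 | 6‑bromo‑2,2‑dimethyl‑8‑(3‑methylbut‑2‑en‑1‑yl)‑2H‑chromene | CC(C)=CCc1cc(Br)cc2c1OC(C)(C)C=C2 | intermediate
10 | triisopropyl borate | CC(C)OB(OC(C)C)OC(C)C | starting material
11 | [2,2‑dimethyl‑8‑(3‑methylbut‑2‑en‑1‑yl)‑2H‑chromen‑6‑yl]boronic acid | CC(C)=CCc1cc(B(O)O)cc2c1OC(C)(C)C=C2 | intermediate
12 | 7‑hydroxy‑4H‑chromen‑4‑one | O=c1ccoc2cc(O)ccc12 | starting material
13 | acetic anhydride | CC(=O)OC(C)=O | starting material
14 | 4‑oxo‑4H‑chromen‑7‑yl acetate | CC(=O)Oc1ccc2c(c1)occc2=O | intermediate
15 | (2R)‑2‑[2,2‑dimethyl‑8‑(3‑methylbut‑2‑en‑1‑yl)‑2H‑chromen‑6‑yl]‑4‑oxo‑3,4‑dihydro‑2H‑chromen‑7‑yl acetate | CC(C)=CCc1cc([C@H]2CC(=O)c3ccc(OC(C)=O)cc3O2)cc2c1OC(C)(C)C=C2 | intermediate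
16 | ent‑abyssinone III, (2R) | CC(C)=CCc1cc([C@H]2CC(=O)c3ccc(O)cc3O2)cc2c1OC(C)(C)C=C2 | target

## Summary

Total steps: 9. Longest linear sequence: 8 (steps 1 → 2 → 3 → 4 → 5 → 6 → 8 → 9); step 7 is a one‑step side branch.

Three steps most likely to fail, each with a fallback:

1. **Step 8 (asymmetric 1,4‑addition).** Risks are low chromone reactivity, protodeboronation of the electron‑rich boronic acid, partial acetate loss, or insufficient ee or the wrong sense.
   Fallback: abandon the C2–aryl disconnection. Formylate 9 (n‑BuLi/DMF), run a Claisen–Schmidt condensation with a 4‑O‑protected 2‑hydroxyacetophenone, and cyclise the 2'‑hydroxychalcone to the racemic flavanone with NaOAc. Then use Ru/TsDPEN asymmetric transfer‑hydrogenation kinetic resolution, which reduces the (2S)‑enantiomer to the flavan‑4‑ol and leaves the (2R)‑flavanone. This caps the yield at 50 %.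

2. **Step 5 (thermal propargyl Claisen/electrocyclisation next to an ortho‑prenyl group).** Risks are competing pathways or decomposition at 185 °C.
   Fallback: build the pyran by a different bond construction. Condense phenol 6 directly with 3‑methylbut‑2‑enal (PhB(OH)2, AcOH, toluene, Dean–Stark), which goes through a benzodioxaborin and o‑quinone methide to the same chromene 9 by oxa‑6π closure.

3. **Step 9 (lipase deacetylation).** The risk is slow turnover on this bulky, poorly soluble substrate.
   Fallback: change the ester carried from step 7 to the 7‑O‑butanoate (butyric anhydride), a better hydrolase substrate, and cleave it by carboxylesterase (pig‑liver esterase) hydrolysis at pH 7 in buffer/co‑solvent. This still never exposes the flavanone to base.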